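**Plan**

- Retrosynthesis: the 14-membered carbocycle is cut at its enoate C=C (intramolecular Horner–Wadsworth–Emmons), then at the bond from the enoate α-carbon to its ring CH2 (phosphonoacetate alkylation), then at the O–CMe2 bond of the oxolane.
- Feature used: the ester-bearing ring CH and the oxolane O–CH are adjacent, and the ring oxygen ends on a CMe2 carbon. Opening the oxolane therefore gives an anti α-alkyl β-hydroxy ester with an isopropenyl group, and its β-keto ester precursor is epimerisable at the α-carbon.
- Further cuts: the carbinol C–H (ketone reduction), the α-carbon–CH2 bond (alkylation), the α-carbon–carbonyl bond (Claisen), and the Z-trisubstituted olefin (Grob fragmentation of a carvone aldol).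
- Forward: the chain stays open through step 6; the oxolane closes in step 7; the 14-membered ring closes last, in step 12.
- Stereochemistry: the oxolane CH next to CMe2 comes from (R)-carvone; the Z-olefin from an anti aldol and an antiperiplanar fragmentation; the ester CH and ether CH from the ketoreductase; the E-enoate from the olefination.

Key step: step 6

Remark: the ketoreductase is taken to be an engineered NADPH-dependent variant chosen from a screening panel for (2S,3S) selectivity on 12. Compound 4 is drawn as the anti aldol formed on the enolate face cis to the isopropenyl group; its C-2 epimer with the same C-2/carbinol relationship would fragment to the same olefin 7.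

**Route**

Step 1
Reactants: 1 (R)-(−)-carvone; 2 3-(tert-butyldimethylsilyloxy)propanal
Product: 4 (2R,5R)-2-[(1R)-3-[(tert-butyldimethylsilyl)oxy]-1-hydroxypropyl]-2-methyl-5-(prop-1-en-2-yl)cyclohexan-1-one, via lithium enolate 3 (not isolated)
Conditions: LiBH(s-Bu)3 (L-Selectride), THF, −78 °C; then 2, −78 °C; AcOH quench
Reagents that add atoms: none
Why: Conjugate hydride addition gives the regiodefined enolate 3, and its reductive aldol reaction with 2 through a Zimmerman–Traxler chair (a ring enolate is necessarily E) should give the anti adduct, which fixes the quaternary carbon and the carbinol relative to each other; the face of attack does not matter for the olefin formed in step 3.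

Step 2
Reactants: 4 the aldol adduct
Product: 5 (1R)-3-[(tert-butyldimethylsilyl)oxy]-1-[(1R,4R)-1-methyl-2-oxo-4-(prop-1-en-2-yl)cyclohexyl]propyl methanesulfonate
Conditions: MsCl, Et3N, CH2Cl2, 0 °C
Reagents that add atoms: methanesulfonyl chloride, CS(=O)(=O)Cl
Why: Mesylation through the sulfene works on hindered secondary alcohols, and the quaternary α-carbon rules out β-elimination toward the ketone.

Step 3
Reactants: 5 the β-mesyloxy ketone
Product: 7 methyl (3R,6Z)-9-[(tert-butyldimethylsilyl)oxy]-6-methyl-3-(prop-1-en-2-yl)non-6-enoate, via hemiketal alkoxide 6 (not isolated)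
Conditions: NaOMe, MeOH, 0 °C to rt
Reagents that add atoms: sodium methoxide, [Na+].[O-]C
Why: Methoxide adds to the ketone and alkoxide 6 expels the antiperiplanar mesylate with cleavage of the ring C–C bond (Grob fragmentation), a stereospecific anti process that turns the anti aldol relationship into the Z-trisubstituted olefin and the ketone carbon into the methyl ester.

Step 4
Reactants: 7 the Z-olefinic methyl ester; 8 methyl acetate
Product: 10 methyl (5R,8Z)-11-[(tert-butyldimethylsilyl)oxy]-8-methyl-3-oxo-5-(prop-1-en-2-yl)undec-8-enoate, via lithium enolate of methyl acetate 9 (not isolated)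
Conditions: 8 (3.5 equiv), LiN(i-Pr)2 (3.4 equiv), THF, −78 °C; then 7, −78 to −20 °C; AcOH quench
Reagents that add atoms: none
Why: Crossed Claisen condensation in which excess enolate 9 acylates on the ester of 7 and the product is held as its enolate, which prevents a second addition; the stereocentre lies β to the carbonyl and is not touched.

Step 5
Reactants: 10 the β-keto ester; 11 3-bromo-1,1-dimethoxypropane
Product: 12 methyl (2RS,5R,8Z)-11-[(tert-butyldimethylsilyl)oxy]-2-(3,3-dimethoxypropyl)-8-methyl-3-oxo-5-(prop-1-en-2-yl)undec-8-enoate (both α-epimers)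
Conditions: K2CO3, Bu4NI (cat.), DMF, 50 °C
Reagents that add atoms: none
Why: Acetoacetic ester alkylation, in which the potassium enolate of the 1,3-dicarbonyl is C-alkylated by the primary halide (iodide formed in situ); the new α-centre is left unselected because it is labile.

Step 6
Reactants: 12 the α-alkyl β-keto ester, epimeric at C-2
Product: 13 methyl (2S,3S,5R,8Z)-11-[(tert-butyldimethylsilyl)oxy]-2-(3,3-dimethoxypropyl)-3-hydroxy-8-methyl-5-(prop-1-en-2-yl)undec-8-enoate
Conditions: ketoreductase (engineered, NADPH-dependent), NADP+ (cat.), i-PrOH, DMSO cosolvent, KH2PO4/K2HPO4 buffer pH 7.5, MgSO4 (2 mM), 30 °C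
Reagents that add atoms: none
Why: The enzyme binds one α-epimer of 12 and transfers the hydride of NADPH to one face of the ketone, while isopropanol regenerates NADPH and the unreactive epimer re-enters through the enol of the β-keto ester at pH 7.5. The closest known reaction type is the ketoreductase-catalysed dynamic reductive kinetic resolution of α-alkyl β-keto esters. No ring is closed and no skeletal bond is formed. The carbinol configuration (3S) is set by the face of hydride delivery in the active site and the α-configuration (2S) by the enzyme's choice between the two interconverting epimers, so both are under catalyst control and the anti pair should result. The step needs anti selectivity, acceptance of a ketone with two large flanking groups, and epimerisation faster than reduction; the 1,3-dicarbonyl acidity of C-2 secures the last, C-5 lies β to the ketone and cannot epimerise, and the first two are met by choosing the variant from a panel.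

Step 7
Reactants: 13 the anti β-hydroxy ester
Product: 15 methyl (2S)-2-[(2S,4R)-4-[(3Z)-6-[(tert-butyldimethylsilyl)oxy]-3-methylhex-3-en-1-yl]-5,5-dimethyloxolan-2-yl]-5,5-dimethoxypentanoate, via organomercury acetate 14 (not isolated)
Conditions: Hg(OAc)2, THF, 0 °C to rt; then NaBH4, 1 M aq. NaOH, −20 to 0 °C
Reagents that add atoms: none
Why: Intramolecular alkoxymercuration–demercuration, in which divalent mercury activates the 1,1-disubstituted olefin (the most reactive olefin class toward it), the carbinol oxygen attacks the tertiary carbon in a Markovnikov 5-exo-trig closure, and NaBH4 replaces mercury by hydrogen so that the former isopropenyl carbon becomes CMe2 and no new stereocentre remains.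

Step 8
Reactants: 15 the oxolane silyl ether
Product: 16 methyl (2S)-2-[(2S,4R)-4-[(3Z)-6-hydroxy-3-methylhex-3-en-1-yl]-5,5-dimethyloxolan-2-yl]-5,5-dimethoxypentanoate
Conditions: Bu4NF, THF, 0 °C to rt; H2O work-up
Reagents that add atoms: none
Why: Fluoride desilylation driven by the Si–F bond; esters, acetal and ether are inert.

Step 9
Reactants: 16 the primary alcohol
Product: 17 methyl (2S)-2-[(2S,4R)-4-[(3Z)-6-iodo-3-methylhex-3-en-1-yl]-5,5-dimethyloxolan-2-yl]-5,5-dimethoxypentanoate
Conditions: I2, PPh3, imidazole, CH2Cl2, 0 °C to rt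
Reagents that add atoms: iodine, II
Why: Appel-type iodination through the alkoxyphosphonium salt with SN2 displacement by iodide, buffered by imidazole so that the acetal survives.

Step 10
Reactants: 17 the homoallylic iodide; 18 methyl 2-(diethoxyphosphoryl)acetate
Product: 20 methyl (2S)-2-[(2S,4R)-4-[(3Z)-7-(diethoxyphosphoryl)-8-methoxy-3-methyl-8-oxooct-3-en-1-yl]-5,5-dimethyloxolan-2-yl]-5,5-dimethoxypentanoate (both epimers at the phosphonate carbon), via sodium phosphonoacetate 19 (not isolated)
Conditions: 18 (1.6 equiv), NaH (1.5 equiv), DMF, 0 °C; then 17, 50 °C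
Reagents that add atoms: none
Why: Phosphonoacetate alkylation, an SN2 reaction of the soft, weakly basic carbanion 19 with a primary iodide; the new phosphonate-bearing centre is formed as a mixture and is destroyed in step 12.

Step 11
Reactants: 20 the phosphonate acetal
Product: 21 methyl (2S)-2-[(2S,4R)-4-[(3Z)-7-(diethoxyphosphoryl)-8-methoxy-3-methyl-8-oxooct-3-en-1-yl]-5,5-dimethyloxolan-2-yl]-5-oxopentanoate
Conditions: TsOH·H2O (cat.), acetone/H2O (10:1), rt
Reagents that add atoms: water, O
Why: Acid-catalysed acetal hydrolysis through the oxocarbenium ion; the tertiary alkyl ether, the esters and the phosphonate are stable to catalytic TsOH at room temperature.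

Step 12
Reactants: 21 the phosphonate aldehyde
Product: 22 dimethyl (1R,4Z,8E,12S,13S)-4,15,15-trimethyl-14-oxabicyclo[11.2.1]hexadeca-4,8-diene-8,12-dicarboxylate (the target)
Conditions: LiCl, DBU, MeCN, slow addition to 1 mM final concentration, rt
Reagents that add atoms: none
Why: Intramolecular Horner–Wadsworth–Emmons reaction in which the lithium-chelated phosphonate is deprotonated by DBU, adds to the aldehyde and loses diethyl phosphate to close the 14-membered ring; reversible addition favours the E-enoate with the ester trans to the β-CH2, and the mild base should leave the epimerisable ester CH untouched.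

**Compound list**

1 | (R)-(−)-carvone | CC1=CC[C@H](CC1=O)C(C)=C | starting material
2 | 3-(tert-butyldimethylsilyloxy)propanal | O=CCCO[Si](C)(C)C(C)(C)C | starting material
3 | lithium (5R)-2-methyl-5-(prop-1-en-2-yl)cyclohex-1-en-1-olate | CC1=C(O[Li])C[C@@H](CC1)C(C)=C | intermediate
4 | (2R,5R)-2-[(1R)-3-[(tert-butyldimethylsilyl)oxy]-1-hydroxypropyl]-2-methyl-5-(prop-1-en-2-yl)cyclohexan-1-one | O=C1C[C@H](C(C)=C)CC[C@]1(C)[C@H](O)CCO[Si](C)(C)C(C)(C)C | intermediate
5 | (1R)-3-[(tert-butyldimethylsilyl)oxy]-1-[(1R,4R)-1-methyl-2-oxo-4-(prop-1-en-2-yl)cyclohexyl]propyl methanesulfonate | O=C1C[C@H](C(C)=C)CC[C@]1(C)[C@H](OS(C)(=O)=O)CCO[Si](C)(C)C(C)(C)C | intermediate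
6 | sodium hemiketal alkoxide of 5 (1-methoxycyclohexan-1-olate, hemiketal carbon undefined) | [Na+].[O-]C1(OC)C[C@H](C(C)=C)CC[C@]1(C)[C@H](OS(C)(=O)=O)CCO[Si](C)(C)C(C)(C)C | intermediate
7 | methyl (3R,6Z)-9-[(tert-butyldimethylsilyl)oxy]-6-methyl-3-(prop-1-en-2-yl)non-6-enoate | COC(=O)C[C@H](C(C)=C)CC/C(C)=C\CCO[Si](C)(C)C(C)(C)C | intermediate
8 | methyl acetate | COC(C)=O | starting material
9 | lithium enolate of methyl acetate | [Li]OC(=C)OC | intermediate
10 | methyl (5R,8Z)-11-[(tert-butyldimethylsilyl)oxy]-8-methyl-3-oxo-5-(prop-1-en-2-yl)undec-8-enoate | COC(=O)CC(=O)C[C@H](C(C)=C)CC/C(C)=C\CCO[Si](C)(C)C(C)(C)C | intermediate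
11 | 3-bromo-1,1-dimethoxypropane | COC(CCBr)OC | starting material
12 | methyl (2RS,5R,8Z)-11-[(tert-butyldimethylsilyl)oxy]-2-(3,3-dimethoxypropyl)-8-methyl-3-oxo-5-(prop-1-en-2-yl)undec-8-enoate | COC(=O)C(CCC(OC)OC)C(=O)C[C@H](C(C)=C)CC/C(C)=C\CCO[Si](C)(C)C(C)(C)C | intermediate
13 | methyl (2S,3S,5R,8Z)-11-[(tert-butyldimethylsilyl)oxy]-2-(3,3-dimethoxypropyl)-3-hydroxy-8-methyl-5-(prop-1-en-2-yl)undec-8-enoate | COC(=O)[C@@H](CCC(OC)OC)[C@@H](O)C[C@H](C(C)=C)CC/C(C)=C\CCO[Si](C)(C)C(C)(C)C | intermediate
14 | organomercury acetate: oxolane 15 with CH2HgOAc in place of one ring methyl group (that carbon undefined) | COC(=O)[C@@H](CCC(OC)OC)[C@@H]1C[C@@H](CC/C(C)=C\CCO[Si](C)(C)C(C)(C)C)C(C)(C[Hg]OC(C)=O)O1 | intermediate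
15 | methyl (2S)-2-[(2S,4R)-4-[(3Z)-6-[(tert-butyldimethylsilyl)oxy]-3-methylhex-3-en-1-yl]-5,5-dimethyloxolan-2-yl]-5,5-dimethoxypentanoate | COC(=O)[C@@H](CCC(OC)OC)[C@@H]1C[C@@H](CC/C(C)=C\CCO[Si](C)(C)C(C)(C)C)C(C)(C)O1 | intermediate
16 | methyl (2S)-2-[(2S,4R)-4-[(3Z)-6-hydroxy-3-methylhex-3-en-1-yl]-5,5-dimethyloxolan-2-yl]-5,5-dimethoxypentanoate | COC(=O)[C@@H](CCC(OC)OC)[C@@H]1C[C@@H](CC/C(C)=C\CCO)C(C)(C)O1 | intermediate
17 | methyl (2S)-2-[(2S,4R)-4-[(3Z)-6-iodo-3-methylhex-3-en-1-yl]-5,5-dimethyloxolan-2-yl]-5,5-dimethoxypentanoate | COC(=O)[C@@H](CCC(OC)OC)[C@@H]1C[C@@H](CC/C(C)=C\CCI)C(C)(C)O1 | intermediate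
18 | methyl 2-(diethoxyphosphoryl)acetate | CCOP(=O)(CC(=O)OC)OCC | starting material
19 | sodium salt of methyl 2-(diethoxyphosphoryl)acetate | [Na+].CCOP(=O)([CH-]C(=O)OC)OCC | intermediate
20 | methyl (2S)-2-[(2S,4R)-4-[(3Z)-7-(diethoxyphosphoryl)-8-methoxy-3-methyl-8-oxooct-3-en-1-yl]-5,5-dimethyloxolan-2-yl]-5,5-dimethoxypentanoate | COC(=O)[C@@H](CCC(OC)OC)[C@@H]1C[C@@H](CC/C(C)=C\CCC(C(=O)OC)P(=O)(OCC)OCC)C(C)(C)O1 | intermediate
21 | methyl (2S)-2-[(2S,4R)-4-[(3Z)-7-(diethoxyphosphoryl)-8-methoxy-3-methyl-8-oxooct-3-en-1-yl]-5,5-dimethyloxolan-2-yl]-5-oxopentanoate | COC(=O)[C@@H](CCC=O)[C@@H]1C[C@@H](CC/C(C)=C\CCC(C(=O)OC)P(=O)(OCC)OCC)C(C)(C)O1 | intermediate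
22 | dimethyl (1R,4Z,8E,12S,13S)-4,15,15-trimethyl-14-oxabicyclo[11.2.1]hexadeca-4,8-diene-8,12-dicarboxylate | COC(=O)/C1=C/CC[C@H](C(=O)OC)[C@@H]2C[C@@H](CC/C(C)=C\CC1)C(C)(C)O2 | target

**Count**

Total steps: 12. Longest linear sequence: 12 steps, from (R)-carvone 1 to 22.

**Steps most likely to fail**

Step 6. The enzyme panel may hold no variant that accepts a ketone flanked by two large groups, or reduction may outrun epimerisation and give a mixture of diastereomers. The two centres would then be set one after the other. Setting out from 10, Noyori hydrogenation with RuCl2[(S)-BINAP] (H2, MeOH), which should leave the isolated olefins untouched, gives methyl (3S,5R,8Z)-11-[(tert-butyldimethylsilyl)oxy]-3-hydroxy-8-methyl-5-(prop-1-en-2-yl)undec-8-enoate F1. Bromide 11 is converted by NaI in acetone (Finkelstein) into 3-iodo-1,1-dimethoxypropane F2. Fráter–Seebach alkylation of the dianion of F1 (LiN(i-Pr)2, 2.2 equiv, THF/DMPU, −78 to −20 °C) with F2 should enter anti to the carbinol substituent in the lithium chelate and comes back to the route at 13.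

Step 12. Oligomerisation may compete with closure of the 14-membered ring, or the enoate geometry may be eroded by ring strain. Ring closure would then be moved to olefin metathesis at the same C=C bond. Setting out from 21, Takai–Lombardo methylenation of the aldehyde (Zn, CH2Br2, TiCl4, THF), which is not basic and leaves the phosphonate alone, gives methyl (2S)-2-[(2S,4R)-4-[(3Z)-7-(diethoxyphosphoryl)-8-methoxy-3-methyl-8-oxooct-3-en-1-yl]-5,5-dimethyloxolan-2-yl]hex-5-enoate F3. Horner–Wadsworth–Emmons reaction of F3 with aqueous formaldehyde (K2CO3) gives the α-methylene ester methyl (2S)-2-[(2S,4R)-4-[(3Z)-7-(methoxycarbonyl)-3-methylocta-3,7-dien-1-yl]-5,5-dimethyloxolan-2-yl]hex-5-enoate F4. Ring-closing metathesis of F4 with the second-generation Grubbs catalyst at high dilution should release ethene and come back to the route at 22, the E-enoate being the expected thermodynamic isomer.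

Step 1. The anti/syn selectivity of the lithium aldol at a fully substituted enolate carbon may be poor, and since the fragmentation is stereospecific this would erode the Z geometry of 7. The aldol would then be run through a boron enolate with a tighter chair. Setting out from 1, conjugate reduction with LiBH(s-Bu)3 and trapping of 3 with Me3SiCl/Et3N gives the isolable silyl enol ether trimethyl{[(5R)-2-methyl-5-(prop-1-en-2-yl)cyclohex-1-en-1-yl]oxy}silane F5, freed from the borane. MeLi (THF, 0 °C) regenerates the lithium enolate, and Bu2BOTf (−78 °C) converts it into the dibutylboron enolate dibutyl{[(5R)-2-methyl-5-(prop-1-en-2-yl)cyclohex-1-en-1-yl]oxy}borane F6. Aldol addition of F6 to 2 at −78 °C with hydrolytic work-up should give the anti adduct with higher selectivity and comes back to the route at 4.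

**Further compounds**

F1 | step 6 | methyl (3S,5R,8Z)-11-[(tert-butyldimethylsilyl)oxy]-3-hydroxy-8-methyl-5-(prop-1-en-2-yl)undec-8-enoate | COC(=O)C[C@@H](O)C[C@H](C(C)=C)CC/C(C)=C\CCO[Si](C)(C)C(C)(C)C
F2 | step 6 | 3-iodo-1,1-dimethoxypropane | COC(CCI)OC
F3 | step 12 | methyl (2S)-2-[(2S,4R)-4-[(3Z)-7-(diethoxyphosphoryl)-8-methoxy-3-methyl-8-oxooct-3-en-1-yl]-5,5-dimethyloxolan-2-yl]hex-5-enoate | COC(=O)[C@@H](CCC=C)[C@@H]1C[C@@H](CC/C(C)=C\CCC(C(=O)OC)P(=O)(OCC)OCC)C(C)(C)O1
F4 | step 12 | methyl (2S)-2-[(2S,4R)-4-[(3Z)-7-(methoxycarbonyl)-3-methylocta-3,7-dien-1-yl]-5,5-dimethyloxolan-2-yl]hex-5-enoate | COC(=O)[C@@H](CCC=C)[C@@H]1C[C@@H](CC/C(C)=C\CCC(=C)C(=O)OC)C(C)(C)O1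
F5 | step 1 | trimethyl{[(5R)-2-methyl-5-(prop-1-en-2-yl)cyclohex-1-en-1-yl]oxy}silane | CC1=C(O[Si](C)(C)C)C[C@@H](CC1)C(C)=C
F6 | step 1 | dibutyl{[(5R)-2-methyl-5-(prop-1-en-2-yl)cyclohex-1-en-1-yl]oxy}borane | CC1=C(OB(CCCC)CCCC)C[C@@H](CC1)C(C)=C
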